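C1≡C2–C3=C4–C5–C6(Cl)–C7–C8–C9(OAc)–C10(OAc)–C11=C12–C13–C14–C15 is the numbering used; the oxocene is O plus C7–C13. The hardest feature is the eight-membered ring with its remote cis C7/C13 pair, set beside the C6 chloride and the trans C9/C10 diester.
Cuts: (i) both acetates and C2–C3 (Sonogashira on an E-vinyl chloride). (ii) In one operation C7–O, C6–Cl and C10–O(acyl) are cut and O–C10 is re-made, which turns the oxocene into a trans-2,5-dihydrofuran with a Z-C6=C7 olefin. (iii) C7–C8 (acetylide plus epoxide), C5–C6 (allylation of acetylene) and C12–C13 (acylation of an acetylide).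
Enabling feature: C10 is the fourth atom from the ring oxygen in both directions (O–C7–C8–C9–C10 and O–C13–C12=C11–C10). The oxocene is therefore the perimeter of a 1-oxoniabicyclo[3.3.0]oct-6-ene whose zero bridge is O–C10. C10 is allylic and has the C9 acyloxy group next to it (a trans diester is the trace of an acetoxonium opening), and C6–Cl/C7–O is the trace of an anti chloroetherification.
Forward ring order: oxirane C9–C10, then dihydrofuran O/C10–C13 (5-exo), then a second five-membered ring O/C7–C10 (5-exo, oxonium ion), then cleavage of the zero bridge to give the oxocene. The chain grows as C8–C12 plus C13–C15, then plus C3–C7, then plus C1–C2.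
Stereochemistry: C13 comes from Noyori transfer hydrogenation and C9/C10 from Sharpless epoxidation. C10 is inverted twice (ring closure, ring expansion). C6 and C7 arise together in the key step by anti addition to the Z-olefin under substrate control (all-exo oxonium ion).

Key step: step 10

Assumption: 1 and 11 are used as the pure E isomers (distilled from the commercial isomer mixtures if necessary). Locants C1–C15 in the text are those of the first line.

Step 1
Reactants: 1 (E)-pent-2-en-4-yn-1-ol; 2 N-methoxy-N-methylpropanamide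
Product: 4 (E)-8-hydroxyoct-6-en-4-yn-3-one, via dilithio enynolate 3 (not isolated)
Conditions: n-BuLi (2.1 equiv), THF, −78 °C; 2, −78 to 0 °C; cold 1 M HCl
Reagents that add atoms: n-butyllithium, [Li]CCCC (lithium, present in 3 only)
Why: Weinreb ketone synthesis with a lithium acetylide, in which the O,C-dianion is acylated only at carbon because the chelated tetrahedral adduct survives until the acidic quench, which also keeps the liberated amine from adding to the ynone; no stereocentre is formed.

Step 2
Reactants: 4 (E)-8-hydroxyoct-6-en-4-yn-3-one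
Product: 5 (2E,6R)-oct-2-en-4-yne-1,6-diol
Conditions: Ru[(R,R)-TsDPEN](p-cymene) (1 mol %), i-PrOH, 25 °C
Reagents that add atoms: none
Why: Noyori asymmetric transfer hydrogenation of an alkynyl ketone, in which the (R,R) catalyst places the alkynyl π system under the arene ligand and delivers hydride to the face that sets C13 as R, while C=C and C≡C are left alone.

Step 3
Reactants: 5 (2E,6R)-oct-2-en-4-yne-1,6-diol
Product: 6 (3R)-1-[(2R,3R)-3-(hydroxymethyl)oxiran-2-yl]pent-1-yn-3-ol
Conditions: Ti(Oi-Pr)4 (0.2 equiv), D-(−)-diethyl tartrate (0.24 equiv), t-BuOOH (decane), 4 Å MS, CH2Cl2, −20 °C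
Reagents that add atoms: tert-butyl hydroperoxide, CC(C)(C)OO
Why: Sharpless asymmetric epoxidation of the E primary allylic alcohol, in which the D-(−)-tartrate catalyst delivers oxygen to the face that gives the trans (9R,10R)-epoxide; the C13 alcohol is propargylic and offers no competing olefin, and this second catalyst-controlled event turns any enantiomeric leakage of step 2 into a separable diastereomer.

Step 4
Reactants: 6 (3R)-1-[(2R,3R)-3-(hydroxymethyl)oxiran-2-yl]pent-1-yn-3-ol
Product: 8 (1R)-1-[(2S,5R)-5-ethyl-2,5-dihydrofuran-2-yl]ethane-1,2-diol, via Z-vinyl epoxide 7 (not isolated)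
Conditions: H2 (1 atm), Lindlar Pd, quinoline, EtOAc, 23 °C; filter; CSA (5 mol %), CH2Cl2, 0 °C
Reagents that add atoms: none
Why: Lindlar semihydrogenation bends the chain so that the C13 hydroxyl reaches the epoxide, and the acid-catalysed 5-exo-tet hydroxy-epoxide opening at the allylic carbon C10 proceeds with inversion (10R to 10S), which should give the trans-2,5-dihydrofuran and release the C9 hydroxyl with retention.

Step 5
Reactants: 8 (1R)-1-[(2S,5R)-5-ethyl-2,5-dihydrofuran-2-yl]ethane-1,2-diol
Product: 10 (2R,5S)-2-ethyl-5-[(2R)-oxiran-2-yl]-2,5-dihydrofuran, via primary tosylate 9 (not isolated)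
Conditions: NaH (2.5 equiv), N-tosylimidazole (1.05 equiv), THF, 0 to 23 °C
Reagents that add atoms: N-tosylimidazole, Cc1ccc(cc1)S(=O)(=O)n1ccnc1 (tosyl group, present in 9 only)
Why: selective sulfonylation of the primary alkoxide followed in the same flask by intramolecular Williamson closure (3-exo-tet), in which the C9–O bond is never broken, so C9 stays R.

Step 6
Reactants: 11 (E)-1,3-dichloroprop-1-ene; 12 ethynylmagnesium bromide
Product: 13 (E)-1-chloropent-1-en-4-yne
Conditions: CuBr·SMe2 (5 mol %), THF, 0 to 40 °C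
Reagents that add atoms: none
Why: copper-catalysed SN2 allylation of an alkynyl Grignard reagent at the allylic chloride; the vinylic C–Cl bond is inert, so its E geometry is kept and it serves as a masked enyne that is inert to electrophilic chlorine.

Step 7
Reactants: 10 (2R,5S)-2-ethyl-5-[(2R)-oxiran-2-yl]-2,5-dihydrofuran; 13 (E)-1-chloropent-1-en-4-yne
Product: 15 (1R,6E)-7-chloro-1-[(2S,5R)-5-ethyl-2,5-dihydrofuran-2-yl]hept-6-en-3-yn-1-ol, via lithium acetylide 14 (not isolated)
Conditions: 13 (1.5 equiv), n-BuLi, THF, −78 °C; BF3·OEt2; 10, −78 °C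
Reagents that add atoms: n-butyllithium, [Li]CCCC (lithium, present in 14 only)
Why: Yamaguchi–Hirao alkynylation, in which the BF3-activated terminal epoxide is opened at the unhindered carbon C8, forming C7–C8 and leaving the C9 stereocentre untouched.

Step 8
Reactants: 15 (1R,6E)-7-chloro-1-[(2S,5R)-5-ethyl-2,5-dihydrofuran-2-yl]hept-6-en-3-yn-1-ol
Product: 16 (1R,3Z,6E)-7-chloro-1-[(2S,5R)-5-ethyl-2,5-dihydrofuran-2-yl]hepta-3,6-dien-1-ol
Conditions: H2 (1 atm, one equivalent taken up), Lindlar Pd, quinoline, EtOAc–hexane, 0 °C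
Reagents that add atoms: none
Why: Lindlar semihydrogenation (syn addition of H2) of the only alkyne sets the Z geometry of C6=C7 on which the C6/C7 relation of the key step depends; the vinylic chloride and the doubly oxygen-flanked ring olefin are taken up far more slowly.

Step 9
Reactants: 16 (1R,3Z,6E)-7-chloro-1-[(2S,5R)-5-ethyl-2,5-dihydrofuran-2-yl]hepta-3,6-dien-1-ol
Product: 17 (1R,3Z,6E)-7-chloro-1-[(2S,5R)-5-ethyl-2,5-dihydrofuran-2-yl]hepta-3,6-dien-1-yl acetate
Conditions: Ac2O, pyridine, DMAP (cat.), CH2Cl2, 0 to 23 °C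
Reagents that add atoms: acetic anhydride, CC(=O)OC(C)=O
Why: DMAP-catalysed acetylation installs the relay nucleophile of the key step at O9 without touching the C9–O bond.

Step 10
Reactants: 17 (1R,3Z,6E)-7-chloro-1-[(2S,5R)-5-ethyl-2,5-dihydrofuran-2-yl]hepta-3,6-dien-1-yl acetate
Product: 20 (2R,4R,5R,6Z,8R)-2-[(1R,3E)-1,4-dichlorobut-3-en-1-yl]-8-ethyl-5-hydroxy-3,4,5,8-tetrahydro-2H-oxocin-4-yl acetate, via bicyclic oxonium ion 18 (not isolated), via acetoxonium ion 19 (not isolated)
Conditions: NCS (1.05 equiv), (CF3)2CHOH–CH2Cl2 (1:1), 0 °C, dark; then H2O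
Reagents that add atoms: N-chlorosuccinimide, O=C1CCC(=O)N1Cl; water, O
Why: Proposed new method: NCS, activated by hydrogen bonding to the fluorinated alcohol, transfers Cl+ to the Z-olefin C6=C7 while the dihydrofuran oxygen attacks C7 from the opposite face (5-exo opening of the incipient chloriranium ion) to give the 1-oxoniabicyclo[3.3.0]oct-6-ene 18, whose zero bridge O–C10 is then broken by backside attack of the C9 acetate carbonyl on the allylic carbon C10 (5-exo-tet closure of the dioxolan-2-ylium ring of 19), so that the oxocene appears as the perimeter of the bicycle without ever being closed head to tail, and water finally adds to the cationic carbon of 19, whose orthoacid collapses to 20. The closest known reaction type is the bromonium-induced ring-expanding bromoetherification of 2-alkenyl-tetrahydrofurans with capture of the bicyclic oxonium ion by a neighbouring carbonate, and what is new here is chlorenium as the trigger, a 2,5-dihydrofuran as the donor ring and an acetate as the relay nucleophile. C6 and C7 follow from stereospecific anti addition to the Z-olefin (only 6R,7R or 6S,7S can form), and the olefin face is chosen in the ring-forming transition state, where the C6 side chain takes the convex (exo) side of the nascent bicycle, trans to the O–C13 bond and on the same side as the C13 ethyl group, the C9 acetate and H-10, which corresponds to 7R and to the cis C7/C13 relation. C10 is inverted (S to R) because the acetate can reach only the lobe anti to the departing oxygen, which makes the C9/C10 oxygen pair trans, while C9 and C13 are spectators whose C–O bonds are never broken. Chemoselectivity rests on C6=C7 being the only electron-rich olefin (C11=C12 is flanked by two C–O bonds, C3=C4 carries chlorine) and the only one with a nucleophile in 5-exo position, exo regiochemistry is the usual outcome for Z-olefins, and of the three C–O+ bonds only O–C10 is both allylic and has an internal nucleophile aligned behind it. The main competitor, direct 6-exo capture of the chloriranium ion by the acetate carbonyl, should lose to the more basic ether oxygen closing a five-membered ring, and once 18 has formed the acetate cannot reach the rear of C7 because C7–C8–C9 is locked in the oxolane ring.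

Step 11
Reactants: 20 (2R,4R,5R,6Z,8R)-2-[(1R,3E)-1,4-dichlorobut-3-en-1-yl]-8-ethyl-5-hydroxy-3,4,5,8-tetrahydro-2H-oxocin-4-yl acetate
Product: 21 (2R,4R,5R,6Z,8R)-2-[(1R,3E)-1,4-dichlorobut-3-en-1-yl]-8-ethyl-3,4,5,8-tetrahydro-2H-oxocine-4,5-diol
Conditions: K2CO3 (0.2 equiv), MeOH, 0 °C
Reagents that add atoms: none
Why: Zemplén-type transesterification frees both hydroxyls, so that no allylic ester meets palladium(0) in step 12 and any acyl migration between O9 and O10 is without consequence; the secondary chloride is not displaced under these mild conditions.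

Step 12
Reactants: 21 (2R,4R,5R,6Z,8R)-2-[(1R,3E)-1,4-dichlorobut-3-en-1-yl]-8-ethyl-3,4,5,8-tetrahydro-2H-oxocine-4,5-diol; 22 ethynyl(trimethyl)silane
Product: 24 (2R,4R,5R,6Z,8R)-2-[(1R,3E)-1-chlorohex-3-en-5-yn-1-yl]-8-ethyl-3,4,5,8-tetrahydro-2H-oxocine-4,5-diol, via silylated enyne diol 23 (not isolated)
Conditions: PdCl2(PhCN)2 (5 mol %), CuI (10 mol %), piperidine, 22, 23 °C; then MeOH, K2CO3, 0 °C
Reagents that add atoms: none
Why: Sonogashira coupling in its amine-solvent variant for vinylic chlorides, in which oxidative addition occurs only at the sp2 C–Cl bond with retention of the E geometry while the secondary alkyl chloride, the allylic ether and the free allylic alcohol are inert to palladium(0), and methanolic carbonate then removes the silyl group in the same flask.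

Step 13
Reactants: 24 (2R,4R,5R,6Z,8R)-2-[(1R,3E)-1-chlorohex-3-en-5-yn-1-yl]-8-ethyl-3,4,5,8-tetrahydro-2H-oxocine-4,5-diol
Product: 25 (2R,4R,5R,6Z,8R)-2-[(1R,3E)-1-chlorohex-3-en-5-yn-1-yl]-8-ethyl-3,4,5,8-tetrahydro-2H-oxocine-4,5-diyl diacetate (target, 6R,7R,9R,10R,13R)
Conditions: Ac2O, pyridine, DMAP (cat.), CH2Cl2, 0 to 23 °C
Reagents that add atoms: acetic anhydride, CC(=O)OC(C)=O
Why: DMAP-catalysed acetylation of both secondary alcohols under non-ionising conditions, in which no bond to a stereocentre is broken and neither the chloride nor the enyne is affected.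

Compound list
1 | (E)-pent-2-en-4-yn-1-ol | OC/C=C/C#C | starting material
2 | N-methoxy-N-methylpropanamide | CCC(=O)N(C)OC | starting material
3 | O,C-dilithio derivative of 1 (dilithio enynolate) | [Li]OC/C=C/C#C[Li] | intermediate
4 | (E)-8-hydroxyoct-6-en-4-yn-3-one | CCC(=O)C#C/C=C/CO | intermediate
5 | (2E,6R)-oct-2-en-4-yne-1,6-diol | CC[C@@H](O)C#C/C=C/CO | intermediate
6 | (3R)-1-[(2R,3R)-3-(hydroxymethyl)oxiran-2-yl]pent-1-yn-3-ol | CC[C@@H](O)C#C[C@H]1O[C@@H]1CO | intermediate
7 | (1Z,3R)-1-[(2R,3R)-3-(hydroxymethyl)oxiran-2-yl]pent-1-en-3-ol (Z-vinyl epoxide) | CC[C@@H](O)/C=C\[C@H]1O[C@@H]1CO | intermediate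
8 | (1R)-1-[(2S,5R)-5-ethyl-2,5-dihydrofuran-2-yl]ethane-1,2-diol (trans-2,5-dihydrofuran) | CC[C@@H]1C=C[C@H](O1)[C@H](O)CO | intermediate
9 | (2R)-2-[(2S,5R)-5-ethyl-2,5-dihydrofuran-2-yl]-2-hydroxyethyl 4-methylbenzenesulfonate (primary tosylate) | CC[C@@H]1C=C[C@H](O1)[C@H](O)COS(=O)(=O)c2ccc(C)cc2 | intermediate
10 | (2R,5S)-2-ethyl-5-[(2R)-oxiran-2-yl]-2,5-dihydrofuran | CC[C@@H]1C=C[C@H](O1)[C@H]2CO2 | intermediate
11 | (E)-1,3-dichloroprop-1-ene | Cl/C=C/CCl | starting material
12 | ethynylmagnesium bromide | C#C[Mg]Br | starting material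
13 | (E)-1-chloropent-1-en-4-yne | C#CC/C=C/Cl | intermediate
14 | lithium acetylide of 13 | [Li]C#CC/C=C/Cl | intermediate
15 | (1R,6E)-7-chloro-1-[(2S,5R)-5-ethyl-2,5-dihydrofuran-2-yl]hept-6-en-3-yn-1-ol | CC[C@@H]1C=C[C@H](O1)[C@H](O)CC#CC/C=C/Cl | intermediate
16 | (1R,3Z,6E)-7-chloro-1-[(2S,5R)-5-ethyl-2,5-dihydrofuran-2-yl]hepta-3,6-dien-1-ol | CC[C@@H]1C=C[C@H](O1)[C@H](O)C/C=C\C/C=C/Cl | intermediate
17 | (1R,3Z,6E)-7-chloro-1-[(2S,5R)-5-ethyl-2,5-dihydrofuran-2-yl]hepta-3,6-dien-1-yl acetate | CC[C@@H]1C=C[C@H](O1)[C@H](OC(C)=O)C/C=C\C/C=C/Cl | intermediate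
18 | 4-acetoxy-2-[(1R,3E)-1,4-dichlorobut-3-en-1-yl]-8-ethyl-1-oxoniabicyclo[3.3.0]oct-6-ene (O+ bonded to C7, C10 and C13; all three substituents exo) | CC[C@@H]1C=C[C@@H]2[O+]1[C@H](C[C@H]2OC(C)=O)[C@H](Cl)C/C=C/Cl | intermediate
19 | 2-methyl-1,3-dioxolan-2-ylium ion trans-fused to the oxocene at C9–C10 (6R,7R,9R,10R,13R) | CC[C@@H]1/C=C\[C@H]2OC(C)=[O+][C@@H]2C[C@@H](O1)[C@H](Cl)C/C=C/Cl | intermediate
20 | (2R,4R,5R,6Z,8R)-2-[(1R,3E)-1,4-dichlorobut-3-en-1-yl]-8-ethyl-5-hydroxy-3,4,5,8-tetrahydro-2H-oxocin-4-yl acetate | CC[C@@H]1/C=C\[C@@H](O)[C@H](OC(C)=O)C[C@@H](O1)[C@H](Cl)C/C=C/Cl | intermediate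
21 | (2R,4R,5R,6Z,8R)-2-[(1R,3E)-1,4-dichlorobut-3-en-1-yl]-8-ethyl-3,4,5,8-tetrahydro-2H-oxocine-4,5-diol | CC[C@@H]1/C=C\[C@@H](O)[C@H](O)C[C@@H](O1)[C@H](Cl)C/C=C/Cl | intermediate
22 | ethynyl(trimethyl)silane | C#C[Si](C)(C)C | starting material
23 | (2R,4R,5R,6Z,8R)-2-[(1R,3E)-1-chloro-6-(trimethylsilyl)hex-3-en-5-yn-1-yl]-8-ethyl-3,4,5,8-tetrahydro-2H-oxocine-4,5-diol | CC[C@@H]1/C=C\[C@@H](O)[C@H](O)C[C@@H](O1)[C@H](Cl)C/C=C/C#C[Si](C)(C)C | intermediate
24 | (2R,4R,5R,6Z,8R)-2-[(1R,3E)-1-chlorohex-3-en-5-yn-1-yl]-8-ethyl-3,4,5,8-tetrahydro-2H-oxocine-4,5-diol | CC[C@@H]1/C=C\[C@@H](O)[C@H](O)C[C@@H](O1)[C@H](Cl)C/C=C/C#C | intermediate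
25 | (2R,4R,5R,6Z,8R)-2-[(1R,3E)-1-chlorohex-3-en-5-yn-1-yl]-8-ethyl-3,4,5,8-tetrahydro-2H-oxocine-4,5-diyl diacetate | C#C/C=C/C[C@@H](Cl)[C@H]1C[C@@H](OC(C)=O)[C@H](OC(C)=O)/C=C\[C@@H](CC)O1 | target

Total step count: 13. Longest linear sequence: 12 (steps 1–5 and 7–13; step 6 is a one-step branch).

Steps most likely to fail

**1. Step 10 (bears the label).**
- Processes at risk: capture of the chloriranium ion by the acetate carbonyl before the ring oxygen engages; irreversible and therefore unselective delivery of chlorenium to both olefin faces; collapse of the oxonium ion by loss of the C13–O bond instead of the C10–O bond.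
- The fallback uses known chemistry only, sets out from 10 and 13, and comes back at 20.
- Hydroalumination of 13 with DIBAL-H (hexane, 50 °C) should give the (E)-alkenylalane F1. n-BuLi turns it into the lithium alanate F2, which opens epoxide 10 at C8 to give the (3E,6E)-dienol F3. Acetylation then gives the acetate F4.
- F4 is submitted to the established bromonium-induced ring expansion of alkenyl-substituted oxolanes (bromodiethylsulfonium bromopentachloroantimonate, MeNO2, −25 °C, then water).
- Here halonium formation is reversible, so the olefin face is chosen by the cyclisation itself. Anti addition to the E-olefin should give the (6S,7R)-bromo hydroxy acetate F5.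
- A Finkelstein-type exchange (LiCl, DMF) then brings in chlorine as a nucleophile with inversion at C6 and returns to 20.

**2. Step 4.**
- Processes at risk: hydrogenolysis of the propargylic C–O bond or over-reduction on palladium; partial ionisation of the vinyl epoxide under acid, which would erode the inversion at C10.
- The fallback sets out from 5 and comes back at 8, and it reverses the order of the redox events so that no epoxide ever meets hydrogen and palladium.
- The enyne 5 is reduced with activated zinc (Zn/Cu/Ag, aqueous MeOH) to (2E,4Z,6R)-octa-2,4-diene-1,6-diol F6.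
- Sharpless epoxidation of F6 with D-(−)-diethyl tartrate takes the E primary allylic olefin and passes through 7, which is closed to 8 in the epoxidation flask by the titanium-bound C13 alkoxide (titanium-mediated C3-selective epoxy alcohol opening with inversion).

**3. Step 7.**
- Processes at risk: prototropic isomerisation of the skipped chloro-enyne anion and base-induced loss of HCl from its vinylic chloride.
- The fallback sets out from 10 and comes back at 15, and it moves the bond formed under basic conditions from the whole C3–C7 fragment to a plain C2 unit.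
- Commercial lithium (trimethylsilyl)acetylide with BF3·OEt2 opens 10 to the silylated homopropargylic alcohol F7, and K2CO3 in MeOH gives the terminal alkyne F8.
- A copper(I)-mediated allylation with 11 (CuI, NaI, K2CO3, DMF) then forms C5–C6 under nearly neutral conditions and gives 15.

Further compounds
F1 | step 10 | [(1E,4E)-5-chloropenta-1,4-dien-1-yl]bis(2-methylpropyl)alumane | CC(C)C[Al](CC(C)C)/C=C/C/C=C/Cl
F2 | step 10 | lithium butyl[(1E,4E)-5-chloropenta-1,4-dien-1-yl]bis(2-methylpropyl)aluminate | [Li+].CCCC[Al-](CC(C)C)(CC(C)C)/C=C/C/C=C/Cl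
F3 | step 10 | (1R,3E,6E)-7-chloro-1-[(2S,5R)-5-ethyl-2,5-dihydrofuran-2-yl]hepta-3,6-dien-1-ol | CC[C@@H]1C=C[C@H](O1)[C@H](O)C/C=C/C/C=C/Cl
F4 | step 10 | (1R,3E,6E)-7-chloro-1-[(2S,5R)-5-ethyl-2,5-dihydrofuran-2-yl]hepta-3,6-dien-1-yl acetate | CC[C@@H]1C=C[C@H](O1)[C@H](OC(C)=O)C/C=C/C/C=C/Cl
F5 | step 10 | (2R,4R,5R,6Z,8R)-2-[(1S,3E)-1-bromo-4-chlorobut-3-en-1-yl]-8-ethyl-5-hydroxy-3,4,5,8-tetrahydro-2H-oxocin-4-yl acetate | CC[C@@H]1/C=C\[C@@H](O)[C@H](OC(C)=O)C[C@@H](O1)[C@@H](Br)C/C=C/Cl
F6 | step 4 | (2E,4Z,6R)-octa-2,4-diene-1,6-diol | CC[C@@H](O)/C=C\C=C\CO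
F7 | step 7 | (1R)-1-[(2S,5R)-5-ethyl-2,5-dihydrofuran-2-yl]-4-(trimethylsilyl)but-3-yn-1-ol | CC[C@@H]1C=C[C@H](O1)[C@H](O)CC#C[Si](C)(C)C
F8 | step 7 | (1R)-1-[(2S,5R)-5-ethyl-2,5-dihydrofuran-2-yl]but-3-yn-1-ol | CC[C@@H]1C=C[C@H](O1)[C@H](O)CC#C
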